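All runs are calculated from invented constants; the scatter is artificial.

The south-west run ended with less other mono adduct than coupling partner charged, 1.64 mM against 5 mM, and its other mono adduct readings had levelled, at 10.7% after 3.00 d and 10.9% after 6.00 d, each good to 0.3 percentage points.

south-west run (percent of the substrate charged)

| time / d | other mono adduct / % | first product / % |
|---|---|---|
| 0.500 | 5.8 | 6.6 |
| 0.833 | 7.4 | 5.6 |
| 1.67 | 10.0 | 3.4 |
| 3.00 | 10.7 | 2.2 |
| 6.00 | 10.9 | 1.5 |

(standard deviation of a reading: 0.3 percentage points)

You take over these flasks:

| setting | south-west | Saturday's | Friday's | Thursday's |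
|---|---|---|---|---|
| substrate | 0.015 M | 0.010 M | 0.010 M | 0.010 M |
| coupling partner | 5 mM | 5.00 mM | 10.0 mM | 25.0 mM |
| remark | run made earlier |  |  |  |
| time |  | 10 d | 10 d | 10 d |

1. final other mono adduct, as a percentage of the substrate charged, for each flask in turn (Saturday's, Friday's, Thursday's)

Each now holds substrate and coupling partner turning into first product and other mono adduct. From the south-west run I take 0.327 mole of other mono adduct per mole of coupling partner charged, the partner yield. Coupling partner was the limiting reagent there by charge. My reckoning for 10 d is:

other mono adduct = partner yield × coupling partner ÷ substrate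

Saturday's: 16.3%
Friday's: 32.7%
Thursday's: 81.8%

I commit to Saturday's figure, where substrate stands in excess. Friday's charges are equal and Thursday's has excess coupling partner, so hold those two loosely. Keep the flasks closed and add no coupling partner, since the yield was read from one charge.

The forecast differs from mine: 12.3%, 22.1% and 42%, on the ground “I assume the plateau is a true equilibrium”.

The flasks give 15.0% on Saturday's, 19.8% on Friday's and 0.573% on Thursday's, so the partner yield is 0.300 on Saturday's and 0.198 on Friday's.

coupling partner + other mono adduct → bis adduct + by-product (k = 4.64 M⁻¹ h⁻¹); coupling partner ⇌ dormant form (K = 1.51, k = 1.27 h⁻¹); coupling partner + first product → bis adduct + by-product (k = 6.97 M⁻¹ h⁻¹); first product + by-product → side product (k = 9.51 M⁻¹ h⁻¹); first product ⇌ isomer of the product (K = 3.10, k = 0.0519 h⁻¹); substrate + coupling partner → first product + by-product (k = 6.43 M⁻¹ h⁻¹); substrate + coupling partner → other mono adduct + by-product (k = 3.96 M⁻¹ h⁻¹) Per unit of coupling partner, other mono adduct is made at 3.96 M⁻¹ h⁻¹ times substrate and lost to bis adduct at 4.64 M⁻¹ h⁻¹ times itself, so the two rates balance at an other mono adduct to substrate ratio of 0.853. That ratio is 0.275 on Saturday's after 10.0 d, 0.837 on Friday's after 5.00 d, and 19.4 on Thursday's after 5.00 d.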